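Of the D charged, 52.0 % stood as X plus E in the noon run at 20.0 min, although D then read 0 %; the spring run gave 49.0 %. So in the noon run 48.0 % of the charge stood in neither of the two products I could read.

| setting | noon | spring | flask |
|---|---|---|---|
| D | 2 M | 2 M | 2.0 M |
| L | 0.056 M | 0.088 M | 0.0400 M |
| remark | run made earlier | run made earlier |  |
| time |  |  | 25 min |

| run | time / min | X / % | E / % | D / % |
|---|---|---|---|---|
| noon | 1.50 | 12 | 2 | 50 |
| noon | 4.00 | 22 | 7 | 19 |
| noon | 8.00 | 25 | 13 | 6 |
| noon | 20.0 | 25 | 27 | 0 |
| spring | 1.50 | 12 | 0 | 48 |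
| spring | 4.00 | 22 | 7 | 19 |
| spring | 8.00 | 24 | 10 | 6 |
| spring | 20.0 | 21 | 28 | 0 |

(standard deviation of a reading: 1.5 percentage points)

- at the start none of D is in solution
- a reading or a percentage of E counts all its forms, free or not

- share of X in X plus E at 30 s
- share of X in X plus E at 3.0 min
- share of X in X plus E at 25 min

I cleared this up by asking what the balance of the charge must be once D reads zero. Pooling both runs at 20.0 min, I defined the hold-up ratio, the unread percentage over the percentage of X, as 2.15. The same sum at 8.00 min, with D counted, gave 2.37, so I assumed that X kept a steady ratio to an unread pool, as in a pre-equilibrium. Then X is the charge minus E, divided by one plus the ratio. I carried the pooled rise of E forward to 34.2 % at 25 min, assuming the lower L of the flask changed nothing. That gave X 20.9 % and a share of 37.9 %.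

The forecast, judging that "Rates therefore look zero order in L over that range", gave 96 %, 82 % and 42 %, the last above my 37.9 %.

The flask gave 87.2 %, 80.4 % and 40.4 %.

    J ⇌ E (K = 0.190, k = 0.0700 /min)
    E ⇌ X (K = 2.60, k = 0.0340 /min)
    X ⇌ J (k = 1.10 /min)
    G ⇌ E, rate k4*(cs4 - [E]) while solid is left; crystals form when [E] > cs4 (solubility = 0.120 M, k = 3.00 /min)
    J + L → Q (k = 3.10 /M/min)
    D ⇌ J, rate k6*(cs6 - [J]) while solid is left; crystals form when [J] > cs6 (solubility = 1.10 M, k = 1.10 /min)

The unread part of the flask at 25.0 min was J, the dissolved D, at 43.9 %, and Q, the product of J with L, at 2.00 %, beside X at 21.9 %. With the flask's E of 32.3 %, the ratio gives X 21.5 %. The neighbour flask with 1.2 M of D held E 14.6 % at 25.0 min, so the same reckoning gives X 27.1 % and a share of 65.0 %. That neighbour held X 27.2 %, and its share stood at 65.0 %.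

(The data were computed from invented constants, and the scatter is random.)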